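**Plan**

- Cuts, in retrosynthetic order: (a) the two ring B aryl–prenyl bonds at C3' and C5' (Stille coupling); (b) the O1–C2 bond of ring C (oxidative closure through a p-quinone methide); (c) the C4–C4a ketone bond (aryl Grignard reagent plus N-methoxy-N-methylamide); (d) the C8–prenyl bond of ring A (directed metalation).
- Enabling feature: ring B with C2, C3 and C4 is a 4-hydroxyphenylpropanoid unit, the skeleton of tyrosine with its α-carbon as C3. The 4'-hydroxyl is para to the benzylic C2 and flanked by the 3'/5' substituents, so oxidation makes C2 the exocyclic carbon of a p-quinone methide that the ring A oxygen O1, six atoms away, can capture.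
- Forward order: ring A (from 4-bromoresorcinol, prenylated at the future C8) and the ring B–C2–C3–C4 chain (from D-tyrosine) are made separately and joined at C4–C4a to an open-chain ketone. Ring C is then closed at O1–C2, the two ring B prenyl groups are coupled on, and the silyl ether is removed.
- Stereochemistry: C3 (R) is the α-carbon of D-tyrosine, its amino group exchanged for hydroxyl with retention. C2 (R) is set in the ring closure under control of C3, the reversible addition settling in the 2,3-trans form.

Key step: step 9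

Remark on the chemistry: the ring A 4-hydroxyl (later 7-OH) is left free from step 8 onward, on the assumption that a phenol para to the ketone is too electron-poor to be oxidised by Ag2O and cannot reach C2 within the molecule. Iodination is placed after the diazotisation because nitrous acid attacks o,o'-diiodophenols.

**Route**

Step 1
Reactants: 1 4-bromoresorcinol
Product: 2 1-bromo-2,4-bis(methoxymethoxy)benzene
Conditions: MOMCl, iPr2NEt, CH2Cl2, 0 °C → rt
Reagents that add atoms: chloromethyl methyl ether, COCCl
Why: Williamson-type O-alkylation of both phenols with the α-chloro ether gives the bis(methoxymethyl) ether, which withstands the amide base and the Grignard chemistry ahead and supplies two ortho-directing groups for step 2.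

Step 2
Reactants: 2 1-bromo-2,4-bis(methoxymethoxy)benzene; 3 prenyl bromide
Product: 5 1-bromo-2,4-bis(methoxymethoxy)-3-(3-methylbut-2-enyl)benzene, via aryllithium 4 (not isolated)
Conditions: lithium 2,2,6,6-tetramethylpiperidide, THF, −78 °C; then CuBr·SMe2 (10 mol %), 3, −78 → 0 °C
Reagents that add atoms: prenyl bromide (compound 3), CC(C)=CCBr
Why: Directed ortho-metalation: the hindered amide base should remove the proton between the two methoxymethoxy groups (the most acidic, doubly chelated site) without attacking the carbon–bromine bond, and copper-catalysed SN2 allylation of aryllithium 4 with the primary allylic bromide places the prenyl group at the future C8.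

Step 3
Reactants: 6 D-tyrosine
Product: 9 (R)-2-hydroxy-3-(4-hydroxyphenyl)propanoic acid, via diazonium carboxylate 7 (not isolated), via alpha-lactone 8 (not isolated)
Conditions: NaNO2, 1 M aq. H2SO4, 0 °C → rt
Reagents that add atoms: water, O
Why: Nitrous acid deamination of an α-amino acid: the carboxylate displaces N2 from 7 with inversion to give α-lactone 8, which water opens with a second inversion, so the hydroxyl replaces the amino group with net retention and the (R) centre that becomes C3 is kept.

Step 4
Reactants: 9 (R)-2-hydroxy-3-(4-hydroxyphenyl)propanoic acid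
Product: 10 (R)-2-hydroxy-3-(4-hydroxy-3,5-diiodophenyl)propanoic acid
Conditions: I2, NaI, 40% aq. EtNH2, 0 °C → rt; then aq. HCl to pH 2
Reagents that add atoms: iodine, [I][I]
Why: Electrophilic aromatic iodination of the phenolate at both positions ortho to the hydroxyl (the para position is blocked), as in the classical preparation of 3,5-diiodotyrosine; the stereocentre is not involved.

Step 5
Reactants: 10 (R)-2-hydroxy-3-(4-hydroxy-3,5-diiodophenyl)propanoic acid
Product: 12 (R)-2-hydroxy-3-(4-hydroxy-3,5-diiodophenyl)-N-methoxy-N-methylpropanamide, via benzotriazolyl ester 11 (not isolated)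
Conditions: MeNHOMe·HCl, EDCI·HCl, HOBt, N-methylmorpholine, CH2Cl2–DMF, 0 °C → rt
Reagents that add atoms: N,O-dimethylhydroxylamine hydrochloride, CNOC.Cl
Why: Carbodiimide amide coupling through active ester 11; the amine should outcompete the secondary alcohol and the hindered phenol as nucleophile, and an α-hydroxy acid has no oxazolone pathway for racemisation.

Step 6
Reactants: 12 (R)-2-hydroxy-3-(4-hydroxy-3,5-diiodophenyl)-N-methoxy-N-methylpropanamide
Product: 14 (R)-2-(tert-butyldimethylsilyloxy)-3-(4-hydroxy-3,5-diiodophenyl)-N-methoxy-N-methylpropanamide, via bis-silyl ether 13 (not isolated)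
Conditions: TBSCl, imidazole, DMF, rt; aqueous work-up; then KHF2, MeOH, rt
Reagents that add atoms: tert-butyldimethylsilyl chloride, CC(C)(C)[Si](C)(C)Cl
Why: Imidazole-promoted silylation covers both hydroxyls, and bifluoride in methanol should then cleave only the aryl silyl ether of the acidic diiodophenol (selective phenolic desilylation), leaving the secondary silyl ether on the future C3 oxygen and freeing the phenol that shields the iodides in step 7.

Step 7
Reactants: 5 1-bromo-2,4-bis(methoxymethoxy)-3-(3-methylbut-2-enyl)benzene; 14 (R)-2-(tert-butyldimethylsilyloxy)-3-(4-hydroxy-3,5-diiodophenyl)-N-methoxy-N-methylpropanamide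
Product: 17 (R)-1-[2,4-bis(methoxymethoxy)-3-(3-methylbut-2-enyl)phenyl]-2-(tert-butyldimethylsilyloxy)-3-(4-hydroxy-3,5-diiodophenyl)propan-1-one, via arylmagnesium bromide 15 (not isolated), via tetrahedral magnesium adduct 16 (not isolated)
Conditions: 5 (2.5 equiv), Mg, LiCl, THF, rt; then 14, THF, −40 → 0 °C; aq. NH4Cl
Reagents that add atoms: none
Why: Weinreb ketone synthesis: magnesium insertion into the carbon–bromine bond of 5 gives 15, one equivalent of which deprotonates the phenol of 14 while a second adds once to the N-methoxy-N-methylamide to give chelated adduct 16, which releases ketone 17 only on quench, so neither over-addition nor epimerisation of the α-silyloxy centre is expected, and the electron-rich magnesium phenoxide ring should resist iodine–magnesium exchange at or below 0 °C.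

Step 8
Reactants: 17 (R)-1-[2,4-bis(methoxymethoxy)-3-(3-methylbut-2-enyl)phenyl]-2-(tert-butyldimethylsilyloxy)-3-(4-hydroxy-3,5-diiodophenyl)propan-1-one
Product: 19 (R)-2-(tert-butyldimethylsilyloxy)-1-[2,4-dihydroxy-3-(3-methylbut-2-enyl)phenyl]-3-(4-hydroxy-3,5-diiodophenyl)propan-1-one, via tris(trimethylsilyl) ether 18 (not isolated)
Conditions: TMSOTf, 2,2'-bipyridyl, MeCN, 0 °C → rt; then H2O, rt
Reagents that add atoms: none
Why: Silyl triflate–bipyridyl cleavage of aromatic methoxymethyl ethers: each aryl acetal is exchanged for a trimethylsilyl ether under nearly neutral conditions and water then frees the phenols, which should spare the secondary silyl ether, the prenyl double bond and the aryl iodides and avoids the protic acid that would cyclise the prenyl group onto its neighbouring hydroxyls.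

Step 9
Reactants: 19 (R)-2-(tert-butyldimethylsilyloxy)-1-[2,4-dihydroxy-3-(3-methylbut-2-enyl)phenyl]-3-(4-hydroxy-3,5-diiodophenyl)propan-1-one
Product: 21 (2R,3R)-3-(tert-butyldimethylsilyloxy)-7-hydroxy-2-(4-hydroxy-3,5-diiodophenyl)-8-(3-methylbut-2-enyl)chroman-4-one, via p-quinone methide 20 (not isolated)
Conditions: Ag2O (3 equiv), 4 Å molecular sieves, CH2Cl2 (0.005 M), dark, rt
Reagents that add atoms: none
Why: Proposed new method: Ag2O should convert the acidic ring B phenol into its silver phenoxide and take two electrons and the C2 proton from it (phenoxyl radical, then disproportionation or a second electron transfer), giving p-quinone methide 20, whose exocyclic carbon C2 is attacked by the ring A 2-hydroxyl in an oxa-1,6-addition that restores the aromaticity of ring B and forms O1–C2. The closest known reaction type is the Ag2O or DDQ oxidative cyclisation of 2'-hydroxydihydrochalcones and 1,3-diarylpropanes to flavanones and flavans through p-quinone methides, which has not been shown with an α-silyloxy ketone or a 3,5-diiodo-4-hydroxyphenyl ring. Ring C closes in the 6-exo-trig mode. The new C2 centre is controlled by the tyrosine-derived C3 centre: attack anti to the bulky silyloxy group is preferred and the addition is reversible through the 4'-phenoxide, so the product should settle as the 2,3-trans isomer with aryl and silyloxy groups both equatorial, which is (2R,3R). The step needs oxidation of ring B alone and ring closure faster than loss of the C3 proton from 20: the iodine atoms block both ortho positions of ring B so that only the para benzylic site can form a quinone methide, the acyl group makes both ring A phenols and the prenyl group beside them inert to Ag2O, and the aprotic, amine-free, dilute medium with the nucleophile held in a six-membered array favours capture over tautomerisation and over intermolecular coupling.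

Step 10
Reactants: 21 (2R,3R)-3-(tert-butyldimethylsilyloxy)-7-hydroxy-2-(4-hydroxy-3,5-diiodophenyl)-8-(3-methylbut-2-enyl)chroman-4-one; 22 tributyl(3-methylbut-2-enyl)stannane
Product: 23 (2R,3R)-3-(tert-butyldimethylsilyloxy)-7-hydroxy-2-[4-hydroxy-3,5-bis(3-methylbut-2-enyl)phenyl]-8-(3-methylbut-2-enyl)chroman-4-one
Conditions: Pd(PPh3)4 (10 mol %), 22 (3 equiv), DMF, 90 °C
Reagents that add atoms: tributyl(3-methylbut-2-enyl)stannane (compound 22), CC(C)=CC[Sn](CCCC)(CCCC)CCCC
Why: Twofold Stille coupling: oxidative addition of zerovalent palladium into each carbon–iodine bond, transmetalation with the allylic stannane and reductive elimination at the less substituted allyl terminus should give the linear prenyl groups, and the conditions tolerate free phenols, the ketone and the silyl ether while the 2,3-trans arrangement remains the thermodynamic one.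

Step 11
Reactants: 23 (2R,3R)-3-(tert-butyldimethylsilyloxy)-7-hydroxy-2-[4-hydroxy-3,5-bis(3-methylbut-2-enyl)phenyl]-8-(3-methylbut-2-enyl)chroman-4-one
Product: 24 (2R,3R)-3,7-dihydroxy-2-[4-hydroxy-3,5-bis(3-methylbut-2-enyl)phenyl]-8-(3-methylbut-2-enyl)chroman-4-one (CNP0316331.1)
Conditions: HF·pyridine, pyridine, THF, 0 °C → rt
Reagents that add atoms: none
Why: Fluoride-mediated cleavage of the secondary silyl ether under buffered, weakly acidic conditions should free the 3-hydroxyl without the base that would open or epimerise the dihydroflavonol and without acid strong enough to cyclise the three o-prenylphenol units.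

**Compound list**

1 | 4-bromoresorcinol (4-bromobenzene-1,3-diol) | Oc1ccc(Br)c(O)c1 | starting material
2 | 1-bromo-2,4-bis(methoxymethoxy)benzene | COCOc1ccc(Br)c(OCOC)c1 | intermediate
3 | prenyl bromide (1-bromo-3-methylbut-2-ene) | CC(C)=CCBr | starting material
4 | [3-bromo-2,6-bis(methoxymethoxy)phenyl]lithium | COCOc1ccc(Br)c(OCOC)c1[Li] | intermediate (not isolated)
5 | 1-bromo-2,4-bis(methoxymethoxy)-3-(3-methylbut-2-enyl)benzene | COCOc1ccc(Br)c(OCOC)c1CC=C(C)C | intermediate
6 | D-tyrosine, (R)-2-amino-3-(4-hydroxyphenyl)propanoic acid | N[C@H](Cc1ccc(O)cc1)C(=O)O | starting material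
7 | (R)-1-carboxylato-2-(4-hydroxyphenyl)ethanediazonium (diazonium carboxylate) | N#[N+][C@H](Cc1ccc(O)cc1)C(=O)[O-] | intermediate (not isolated)
8 | (S)-3-(4-hydroxybenzyl)oxiran-2-one (α-lactone) | O=C1O[C@H]1Cc2ccc(O)cc2 | intermediate (not isolated)
9 | (R)-2-hydroxy-3-(4-hydroxyphenyl)propanoic acid | O[C@H](Cc1ccc(O)cc1)C(=O)O | intermediate
10 | (R)-2-hydroxy-3-(4-hydroxy-3,5-diiodophenyl)propanoic acid | O[C@H](Cc1cc(I)c(O)c(I)c1)C(=O)O | intermediate
11 | benzotriazol-1-yl (R)-2-hydroxy-3-(4-hydroxy-3,5-diiodophenyl)propanoate | O[C@H](Cc1cc(I)c(O)c(I)c1)C(=O)On1nnc2ccccc12 | intermediate (not isolated)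
12 | (R)-2-hydroxy-3-(4-hydroxy-3,5-diiodophenyl)-N-methoxy-N-methylpropanamide | O[C@H](Cc1cc(I)c(O)c(I)c1)C(=O)N(C)OC | intermediate
13 | (R)-2-(tert-butyldimethylsilyloxy)-3-[4-(tert-butyldimethylsilyloxy)-3,5-diiodophenyl]-N-methoxy-N-methylpropanamide | CC(C)(C)[Si](C)(C)O[C@H](Cc1cc(I)c(O[Si](C)(C)C(C)(C)C)c(I)c1)C(=O)N(C)OC | intermediate (not isolated)
14 | (R)-2-(tert-butyldimethylsilyloxy)-3-(4-hydroxy-3,5-diiodophenyl)-N-methoxy-N-methylpropanamide | CC(C)(C)[Si](C)(C)O[C@H](Cc1cc(I)c(O)c(I)c1)C(=O)N(C)OC | intermediate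
15 | [2,4-bis(methoxymethoxy)-3-(3-methylbut-2-enyl)phenyl]magnesium bromide | COCOc1ccc([Mg]Br)c(OCOC)c1CC=C(C)C | intermediate (not isolated)
16 | bis(bromomagnesium) alkoxide–phenoxide of (2R)-1-[2,4-bis(methoxymethoxy)-3-(3-methylbut-2-enyl)phenyl]-2-(tert-butyldimethylsilyloxy)-3-(4-hydroxy-3,5-diiodophenyl)-1-[methoxy(methyl)amino]propan-1-ol (C1 unassigned) | COCOc1ccc(C(O[Mg]Br)(N(C)OC)[C@@H](Cc2cc(I)c(O[Mg]Br)c(I)c2)O[Si](C)(C)C(C)(C)C)c(OCOC)c1CC=C(C)C | intermediate (not isolated)
17 | (R)-1-[2,4-bis(methoxymethoxy)-3-(3-methylbut-2-enyl)phenyl]-2-(tert-butyldimethylsilyloxy)-3-(4-hydroxy-3,5-diiodophenyl)propan-1-one | COCOc1ccc(C(=O)[C@@H](Cc2cc(I)c(O)c(I)c2)O[Si](C)(C)C(C)(C)C)c(OCOC)c1CC=C(C)C | intermediate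
18 | (R)-2-(tert-butyldimethylsilyloxy)-1-[3-(3-methylbut-2-enyl)-2,4-bis(trimethylsilyloxy)phenyl]-3-[3,5-diiodo-4-(trimethylsilyloxy)phenyl]propan-1-one | CC(C)=CCc1c(O[Si](C)(C)C)ccc(C(=O)[C@@H](Cc2cc(I)c(O[Si](C)(C)C)c(I)c2)O[Si](C)(C)C(C)(C)C)c1O[Si](C)(C)C | intermediate (not isolated)
19 | (R)-2-(tert-butyldimethylsilyloxy)-1-[2,4-dihydroxy-3-(3-methylbut-2-enyl)phenyl]-3-(4-hydroxy-3,5-diiodophenyl)propan-1-one | CC(C)=CCc1c(O)ccc(C(=O)[C@@H](Cc2cc(I)c(O)c(I)c2)O[Si](C)(C)C(C)(C)C)c1O | intermediate
20 | 4-[(2R)-2-(tert-butyldimethylsilyloxy)-3-[2,4-dihydroxy-3-(3-methylbut-2-enyl)phenyl]-3-oxopropylidene]-2,6-diiodocyclohexa-2,5-dien-1-one | CC(C)=CCc1c(O)ccc(C(=O)[C@@H](C=C2C=C(I)C(=O)C(I)=C2)O[Si](C)(C)C(C)(C)C)c1O | intermediate (not isolated)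
21 | (2R,3R)-3-(tert-butyldimethylsilyloxy)-7-hydroxy-2-(4-hydroxy-3,5-diiodophenyl)-8-(3-methylbut-2-enyl)chroman-4-one | Oc1c(I)cc([C@H]2Oc3c(ccc(O)c3CC=C(C)C)C(=O)[C@@H]2O[Si](C)(C)C(C)(C)C)cc1I | intermediate
22 | tributyl(3-methylbut-2-enyl)stannane | CC(C)=CC[Sn](CCCC)(CCCC)CCCC | starting material
23 | (2R,3R)-3-(tert-butyldimethylsilyloxy)-7-hydroxy-2-[4-hydroxy-3,5-bis(3-methylbut-2-enyl)phenyl]-8-(3-methylbut-2-enyl)chroman-4-one | CC(C)=CCc1cc([C@H]2Oc3c(ccc(O)c3CC=C(C)C)C(=O)[C@@H]2O[Si](C)(C)C(C)(C)C)cc(CC=C(C)C)c1O | intermediate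
24 | (2R,3R)-3,7-dihydroxy-2-[4-hydroxy-3,5-bis(3-methylbut-2-enyl)phenyl]-8-(3-methylbut-2-enyl)chroman-4-one (CNP0316331.1) | CC(C)=CCc1cc([C@H]2Oc3c(ccc(O)c3CC=C(C)C)C(=O)[C@@H]2O)cc(CC=C(C)C)c1O | target

**Step count**

Total: 11 steps. Longest linear sequence: 9 steps (D-tyrosine 6 to target 24, steps 3–11). The ring A branch (steps 1–2) joins at step 7.

**Steps most likely to fail**

1. Step 9 (carries the "Proposed new method" label). What may go wrong: the silver phenoxide is not oxidised, the diiodophenoxyl radical couples with a second molecule instead of losing the C2 hydrogen, or 20 tautomerises by loss of the C3 proton so that the stereocentre is erased. The fallback uses the established chalcone epoxide route to dihydroflavonols, sets out from 5 and comes back at 24.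
   - Grignard reagent 15, made from 5 as in step 7, would be acylated with N-methoxy-N-methylacetamide to 1-[2,4-bis(methoxymethoxy)-3-(3-methylbut-2-enyl)phenyl]ethanone F1.
   - Commercial 4-hydroxy-3,5-diiodobenzaldehyde would be protected (MOMCl, iPr2NEt) as 3,5-diiodo-4-(methoxymethoxy)benzaldehyde F2.
   - Claisen–Schmidt condensation of F1 with F2 (KOH, EtOH) should give (E)-1-[2,4-bis(methoxymethoxy)-3-(3-methylbut-2-enyl)phenyl]-3-[3,5-diiodo-4-(methoxymethoxy)phenyl]prop-2-en-1-one F3.
   - Juliá–Colonna epoxidation (poly-L-leucine, urea–H2O2, DBU, THF) should give [2,4-bis(methoxymethoxy)-3-(3-methylbut-2-enyl)phenyl][(2R,3S)-3-[3,5-diiodo-4-(methoxymethoxy)phenyl]oxiran-2-yl]methanone F4.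
   - HCl in MeOH–THF would remove the three methoxymethyl groups and let the freed 2'-hydroxyl open the epoxide at the benzylic carbon with inversion. The product would be (2R,3R)-3,7-dihydroxy-2-(4-hydroxy-3,5-diiodophenyl)-8-(3-methylbut-2-enyl)chroman-4-one F5, whose C3 configuration comes from the epoxide.
   - F5 would be coupled with 22 under the conditions of step 10, which gives 24 directly, so no silyl ether is needed on this path.

2. Step 10. What may go wrong: reductive elimination at the more substituted allyl terminus (1,1-dimethylallyl in place of prenyl), protodeiodination, or stalling after the first coupling beside the free phenol. The fallback sets out from 21 and comes back at 23.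
   - Stille coupling with allyltributylstannane (Pd(PPh3)4, DMF, 90 °C), which has no regiochemical ambiguity, should give (2R,3R)-3-(tert-butyldimethylsilyloxy)-2-(3,5-diallyl-4-hydroxyphenyl)-7-hydroxy-8-(3-methylbut-2-enyl)chroman-4-one F6.
   - Cross-metathesis of F6 with excess 2-methylbut-2-ene (second-generation Grubbs catalyst, CH2Cl2, 40 °C) would turn each allyl into a prenyl group and give 23; the ring A prenyl group only exchanges degenerately.

3. Step 7. What may go wrong: iodine–magnesium exchange on ring B during the hours at 0 °C that the amide needs, or incomplete addition to the sparingly soluble magnesium phenoxide. The fallback sets out from 14 and comes back at 17.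
   - Reduction of 14 with iBu2AlH (THF, −78 °C) should give (R)-2-(tert-butyldimethylsilyloxy)-3-(4-hydroxy-3,5-diiodophenyl)propanal F7.
   - Addition of 15 at −78 °C, where an aldehyde reacts within minutes and exchange is frozen, should give (2R)-1-[2,4-bis(methoxymethoxy)-3-(3-methylbut-2-enyl)phenyl]-2-(tert-butyldimethylsilyloxy)-3-(4-hydroxy-3,5-diiodophenyl)propan-1-ol F8 as a mixture of C1 epimers.
   - Oxidation with Dess–Martin periodinane (NaHCO3, CH2Cl2) would give 17.

**Further compounds**

F1 | step 9 | 1-[2,4-bis(methoxymethoxy)-3-(3-methylbut-2-enyl)phenyl]ethanone | COCOc1ccc(C(C)=O)c(OCOC)c1CC=C(C)C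
F2 | step 9 | 3,5-diiodo-4-(methoxymethoxy)benzaldehyde | COCOc1c(I)cc(C=O)cc1I
F3 | step 9 | (E)-1-[2,4-bis(methoxymethoxy)-3-(3-methylbut-2-enyl)phenyl]-3-[3,5-diiodo-4-(methoxymethoxy)phenyl]prop-2-en-1-one | COCOc1ccc(C(=O)/C=C/c2cc(I)c(OCOC)c(I)c2)c(OCOC)c1CC=C(C)C
F4 | step 9 | [2,4-bis(methoxymethoxy)-3-(3-methylbut-2-enyl)phenyl][(2R,3S)-3-[3,5-diiodo-4-(methoxymethoxy)phenyl]oxiran-2-yl]methanone | COCOc1ccc(C(=O)[C@@H]2O[C@H]2c3cc(I)c(OCOC)c(I)c3)c(OCOC)c1CC=C(C)C
F5 | step 9 | (2R,3R)-3,7-dihydroxy-2-(4-hydroxy-3,5-diiodophenyl)-8-(3-methylbut-2-enyl)chroman-4-one | Oc1c(I)cc([C@H]2Oc3c(ccc(O)c3CC=C(C)C)C(=O)[C@@H]2O)cc1I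
F6 | step 10 | (2R,3R)-3-(tert-butyldimethylsilyloxy)-2-(3,5-diallyl-4-hydroxyphenyl)-7-hydroxy-8-(3-methylbut-2-enyl)chroman-4-one | C=CCc1cc([C@H]2Oc3c(ccc(O)c3CC=C(C)C)C(=O)[C@@H]2O[Si](C)(C)C(C)(C)C)cc(CC=C)c1O
F7 | step 7 | (R)-2-(tert-butyldimethylsilyloxy)-3-(4-hydroxy-3,5-diiodophenyl)propanal | CC(C)(C)[Si](C)(C)O[C@H](Cc1cc(I)c(O)c(I)c1)C=O
F8 | step 7 | (2R)-1-[2,4-bis(methoxymethoxy)-3-(3-methylbut-2-enyl)phenyl]-2-(tert-butyldimethylsilyloxy)-3-(4-hydroxy-3,5-diiodophenyl)propan-1-ol (both C1 epimers) | COCOc1ccc(C(O)[C@@H](Cc2cc(I)c(O)c(I)c2)O[Si](C)(C)C(C)(C)C)c(OCOC)c1CC=C(C)C
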